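Ring B is opened retrosynthetically across two bonds, C(aroyl)–C(O) and C(CH2)–C(H). The feature exploited is its substitution pattern: oxygen, the diaryl ketone carbon and the benzylic CH2 occupy three contiguous ring B carbons, and the remaining three carbons are CH. Two ring atoms can therefore come from an alkyne and four from 1-methoxycyclohexa-1,3-diene. The precursor is an aryl ynone that already holds ring A, the ketone and a diethyl acetal arm. One thermal cycloaddition with loss of ethylene delivers aromatic ring B and the tetra-ortho-substituted benzophenone together. A dioxinone then converts the acetal arm into the 4-hydroxypyranone, and the three methyl ethers are cleaved last.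

Key step: step 4

Remark on the chemistry:
- The target has no stereocentre. The carbinols of steps 2 and 6 and the bridged adduct of step 4 are racemic, and their stereocentres are erased later.
- Ring A stays as its methyl ethers until the alkyne is consumed, because a free ortho-phenol would add to the ynone.
- The pyranone is drawn as the 4-hydroxy-2H-pyran-2-one tautomer.
- All four starting materials are taken to be catalogue items.

Step 1
Reactants: 1 1-ethyl-3,5-dimethoxybenzene
Product: 3 2-ethyl-4,6-dimethoxybenzaldehyde, via aryl iminium chloride 2 (not isolated)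
Conditions: POCl3, DMF, 0 °C to 60 °C; then ice–water
Reagents that add atoms: N,N-dimethylformamide CN(C)C=O; water O
Why: Vilsmeier–Haack formylation, in which the chloroiminium ion attacks one of the two equivalent ring carbons lying para to one methoxy group and ortho to the other, the usual outcome for 5-alkylresorcinol dimethyl ethers, and hydrolysis of iminium salt 2 releases the aldehyde next to the ethyl group.

Step 2
Reactants: 3 2-ethyl-4,6-dimethoxybenzaldehyde; 4 4,4-diethoxybut-1-yne
Product: 6 5,5-diethoxy-1-(2-ethyl-4,6-dimethoxyphenyl)pent-2-yn-1-ol (racemic), via lithium acetylide 5 (not isolated)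
Conditions: 4, n-BuLi, THF, −78 °C; then 3, −78 to 0 °C; aq. NH4Cl
Reagents that add atoms: none
Why: 1,2-addition of a lithium acetylide to an aldehyde, in which the slim nucleophile reaches the doubly ortho-substituted formyl group, the acetal is inert to organolithium reagents, and the new carbinol centre forms racemic and is erased in step 3.

Step 3
Reactants: 6 5,5-diethoxy-1-(2-ethyl-4,6-dimethoxyphenyl)pent-2-yn-1-ol
Product: 7 5,5-diethoxy-1-(2-ethyl-4,6-dimethoxyphenyl)pent-2-yn-1-one
Conditions: activated MnO2 (excess), CH2Cl2, rt; filtered and used without chromatography on basic media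
Reagents that add atoms: none
Why: MnO2 oxidation of an alcohol that is both benzylic and propargylic runs on the solid surface without acid or base, so neither the acetal nor the base-sensitive propargylic CH2 of the new ynone is disturbed.

Step 4
Reactants: 7 5,5-diethoxy-1-(2-ethyl-4,6-dimethoxyphenyl)pent-2-yn-1-one; 8 1-methoxycyclohexa-1,3-diene
Product: 10 [2-(2,2-diethoxyethyl)-6-methoxyphenyl](2-ethyl-4,6-dimethoxyphenyl)methanone, via bridged bicyclo[2.2.2]octadiene adduct 9 (not isolated)
Conditions: 8 (5 equiv), 2,6-di-tert-butyl-4-methylphenol (BHT, 5 mol %), mesitylene, silanised pressure tube, 175 °C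
Reagents that add atoms: none
Why: This is an Alder–Rickert reaction, that is a normal-electron-demand intermolecular [4+2] cycloaddition of electron-rich diene 8 across the triple bond of ynone 7 to give bridged adduct 9, followed at the same temperature by retro-[4+2] loss of the ethano bridge as ethylene, which is irreversible because a gas escapes and an arene forms. The closest known reaction type is the preparation of 6-alkyl-2-methoxybenzoates and 2-acylanisoles from 1-alkoxycyclohexa-1,3-dienes and alk-2-ynoates or alkynyl ketones. Ring B is closed by intermolecular cycloaddition, both new bonds (aroyl-bearing carbon to C–OMe, CH2-bearing carbon to CH) arising in one pericyclic event, and no oxidant is needed because the alkyne supplies the missing unsaturation. No stereocentre remains, since the two bridgehead centres of racemic 9 are flattened on aromatisation. The step needs regioselectivity, and matched polarisation secures it: the diene terminus remote from methoxy is the most nucleophilic carbon and the alkyne carbon β to the carbonyl is the most electrophilic, so methoxy ends up next to the aroyl group. Ring A is twisted out of the carbonyl plane by its two ortho substituents, so its donor oxygens scarcely deactivate the ynone, while the neutral hydrocarbon medium, silanised glass and BHT protect the propargylic CH2, the acetal and the enol ether.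

Step 5
Reactants: 10 [2-(2,2-diethoxyethyl)-6-methoxyphenyl](2-ethyl-4,6-dimethoxyphenyl)methanone
Product: 11 2-[2-(2-ethyl-4,6-dimethoxybenzoyl)-3-methoxyphenyl]acetaldehyde
Conditions: 1 M aq. HCl (catalytic), THF, rt; neutral work-up, used crude
Reagents that add atoms: water O
Why: Acid-catalysed acetal hydrolysis leaves the aryl methyl ethers and the shielded diaryl ketone untouched, any reversible closure of the keto aldehyde to a benzopyrylium ion is undone by water on neutralisation, and the enolisable aldehyde is carried forward without chromatography.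

Step 6
Reactants: 11 2-[2-(2-ethyl-4,6-dimethoxybenzoyl)-3-methoxyphenyl]acetaldehyde; 12 2,2,6-trimethyl-4H-1,3-dioxin-4-one
Product: 14 6-{3-[2-(2-ethyl-4,6-dimethoxybenzoyl)-3-methoxyphenyl]-2-hydroxypropyl}-2,2-dimethyl-4H-1,3-dioxin-4-one (racemic), via lithium dienolate 13 (not isolated)
Conditions: 12 (1.5 equiv), LiN(iPr)2, THF, −78 °C; then 11, −78 °C; AcOH quench at −78 °C
Reagents that add atoms: none
Why: Vinylogous aldol addition, in which lithium dienolate 13 reacts through its exocyclic γ-carbon with the unhindered aldehyde far faster than with the tetra-ortho-substituted ketone, low temperature and a cold acid quench limit enolisation and retro-aldol cleavage, and the new carbinol centre is racemic and is erased in step 7.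

Step 7
Reactants: 14 6-{3-[2-(2-ethyl-4,6-dimethoxybenzoyl)-3-methoxyphenyl]-2-hydroxypropyl}-2,2-dimethyl-4H-1,3-dioxin-4-one
Product: 15 6-{3-[2-(2-ethyl-4,6-dimethoxybenzoyl)-3-methoxyphenyl]-2-oxopropyl}-2,2-dimethyl-4H-1,3-dioxin-4-one
Conditions: Dess–Martin periodinane (1.2 equiv), CH2Cl2, 0 °C to rt
Reagents that add atoms: none
Why: Dess–Martin oxidation converts the secondary alcohol into the ketone under near-neutral conditions, which avoids base-induced aldol closure of the active methylene onto the diaryl ketone.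

Step 8
Reactants: 15 6-{3-[2-(2-ethyl-4,6-dimethoxybenzoyl)-3-methoxyphenyl]-2-oxopropyl}-2,2-dimethyl-4H-1,3-dioxin-4-one
Product: 17 6-{[2-(2-ethyl-4,6-dimethoxybenzoyl)-3-methoxyphenyl]methyl}-4-hydroxy-2H-pyran-2-one, via acylketene 16 (not isolated)
Conditions: toluene, 110 °C
Reagents that add atoms: none
Why: Thermal retro-[4+2] fragmentation of the dioxinone expels acetone, and acylketene 16 is captured by the enol oxygen of the δ-ketone in a six-membered lactonisation, the standard dioxinone route to 6-substituted 4-hydroxy-2-pyranones.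

Step 9
Reactants: 17 6-{[2-(2-ethyl-4,6-dimethoxybenzoyl)-3-methoxyphenyl]methyl}-4-hydroxy-2H-pyran-2-one
Product: 18 6-{[2-(2-ethyl-4,6-dihydroxybenzoyl)-3-hydroxyphenyl]methyl}-4-hydroxy-2H-pyran-2-one (target CNP0234555.0)
Conditions: BBr3 (10 equiv), CH2Cl2, −78 °C to rt; then H2O
Reagents that add atoms: none
Why: BBr3 ether cleavage works here because all three methoxy groups are ortho or para to the ketone, the two ortho ones being helped by chelation of boron, while the pyranone only forms a borate that water releases and the acidic medium avoids the base-induced xanthone closure open to 2-hydroxy-2'-methoxybenzophenones.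

Compound list
1 | 1-ethyl-3,5-dimethoxybenzene | CCc1cc(OC)cc(OC)c1 | starting material
2 | [(2-ethyl-4,6-dimethoxyphenyl)methylidene]dimethylazanium chloride (aryl iminium chloride) | CCc1cc(OC)cc(OC)c1C=[N+](C)C.[Cl-] | intermediate
3 | 2-ethyl-4,6-dimethoxybenzaldehyde | CCc1cc(OC)cc(OC)c1C=O | intermediate
4 | 4,4-diethoxybut-1-yne | C#CCC(OCC)OCC | starting material
5 | (4,4-diethoxybut-1-yn-1-yl)lithium (lithium acetylide) | [Li]C#CCC(OCC)OCC | intermediate
6 | 5,5-diethoxy-1-(2-ethyl-4,6-dimethoxyphenyl)pent-2-yn-1-ol, racemic | CCc1cc(OC)cc(OC)c1C(O)C#CCC(OCC)OCC | intermediate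
7 | 5,5-diethoxy-1-(2-ethyl-4,6-dimethoxyphenyl)pent-2-yn-1-one | CCc1cc(OC)cc(OC)c1C(=O)C#CCC(OCC)OCC | intermediate
8 | 1-methoxycyclohexa-1,3-diene | COC1=CC=CCC1 | starting material
9 | [3-(2,2-diethoxyethyl)-1-methoxybicyclo[2.2.2]octa-2,5-dien-2-yl](2-ethyl-4,6-dimethoxyphenyl)methanone, racemic | COC12CCC(C=C1)C(CC(OCC)OCC)=C2C(=O)c1c(CC)cc(OC)cc1OC | intermediate
10 | [2-(2,2-diethoxyethyl)-6-methoxyphenyl](2-ethyl-4,6-dimethoxyphenyl)methanone | CCc1cc(OC)cc(OC)c1C(=O)c1c(OC)cccc1CC(OCC)OCC | intermediate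
11 | 2-[2-(2-ethyl-4,6-dimethoxybenzoyl)-3-methoxyphenyl]acetaldehyde | CCc1cc(OC)cc(OC)c1C(=O)c1c(OC)cccc1CC=O | intermediate
12 | 2,2,6-trimethyl-4H-1,3-dioxin-4-one | CC1=CC(=O)OC(C)(C)O1 | starting material
13 | lithium 2,2-dimethyl-6-methylidene-6H-1,3-dioxin-4-olate (lithium dienolate) | [Li+].C=C1C=C([O-])OC(C)(C)O1 | intermediate
14 | 6-{3-[2-(2-ethyl-4,6-dimethoxybenzoyl)-3-methoxyphenyl]-2-hydroxypropyl}-2,2-dimethyl-4H-1,3-dioxin-4-one, racemic | CCc1cc(OC)cc(OC)c1C(=O)c1c(OC)cccc1CC(O)CC1=CC(=O)OC(C)(C)O1 | intermediate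
15 | 6-{3-[2-(2-ethyl-4,6-dimethoxybenzoyl)-3-methoxyphenyl]-2-oxopropyl}-2,2-dimethyl-4H-1,3-dioxin-4-one | CCc1cc(OC)cc(OC)c1C(=O)c1c(OC)cccc1CC(=O)CC1=CC(=O)OC(C)(C)O1 | intermediate
16 | 6-[2-(2-ethyl-4,6-dimethoxybenzoyl)-3-methoxyphenyl]hex-1-ene-1,3,5-trione (acylketene) | CCc1cc(OC)cc(OC)c1C(=O)c1c(OC)cccc1CC(=O)CC(=O)C=C=O | intermediate
17 | 6-{[2-(2-ethyl-4,6-dimethoxybenzoyl)-3-methoxyphenyl]methyl}-4-hydroxy-2H-pyran-2-one | CCc1cc(OC)cc(OC)c1C(=O)c1c(OC)cccc1Cc1cc(O)cc(=O)o1 | intermediate
18 | 6-{[2-(2-ethyl-4,6-dihydroxybenzoyl)-3-hydroxyphenyl]methyl}-4-hydroxy-2H-pyran-2-one | CCc1cc(O)cc(O)c1C(=O)c1c(O)cccc1Cc1cc(O)cc(=O)o1 | target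

Total step count: 9
Longest linear sequence: 9 steps (1 to 18)

Steps most likely to fail

Step 4.
- What may go wrong: the crowded, doubly substituted triple bond may react too slowly. Prototropic shift of the propargylic CH2, elimination of ethanol from the acetal, thermal hydrogen shifts within the diene, or erosion of regiocontrol by the bulky aroyl group could then take over.
- Fallback: ring B is built on a smaller and more electrophilic dienophile, and the hindered ketone is made afterwards. It sets out from 5, 8 and 1 and returns at 10.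
- Acetylide 5 is formylated with DMF and quenched into aq. KH2PO4 to give 5,5-diethoxypent-2-ynal F1.
- F1 and 8 are warmed in toluene at about 110 °C to form 3-(2,2-diethoxyethyl)-1-methoxybicyclo[2.2.2]octa-2,5-diene-2-carbaldehyde F2. Brief heating to 170 °C expels ethylene and gives 2-(2,2-diethoxyethyl)-6-methoxybenzaldehyde F3.
- Separately, 1 is brominated with N-bromosuccinimide in MeCN to 2-bromo-1-ethyl-3,5-dimethoxybenzene F4. Bromine–lithium exchange with n-BuLi at −78 °C gives (2-ethyl-4,6-dimethoxyphenyl)lithium F5.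
- Addition of F5 to F3 gives [2-(2,2-diethoxyethyl)-6-methoxyphenyl](2-ethyl-4,6-dimethoxyphenyl)methanol F6. Dess–Martin oxidation of F6 gives 10.

Step 6.
- What may go wrong: proton transfer from the acidic α-CH2 of the arylacetaldehyde to the basic dienolate, followed by self-condensation of the aldehyde, and retro-aldol cleavage on warming.
- Fallback: the basic nucleophile is replaced by a neutral silyl dienol ether under Lewis acid activation, a vinylogous Mukaiyama aldol. It sets out from 13 and 11 and returns at 14.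
- Dienolate 13 is trapped with Me3SiCl and distilled to give 2,2-dimethyl-4-methylidene-6-(trimethylsilyloxy)-4H-1,3-dioxine F7.
- F7 and 11 are combined with BF3·OEt2 in CH2Cl2 at −78 °C, and aqueous work-up releases 14.

Step 9.
- What may go wrong: incomplete cleavage of the ether para to the ketone, or Lewis-acid-driven cyclodehydration between the activated ketone and the nucleophilic pyranone during the long exposure that full cleavage demands.
- Fallback: the protecting-group plan is changed so that only a chelation-assisted methyl ether and two benzyl ethers remain at the end. It sets out from 3 and returns at 18.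
- Aldehyde 3 is demethylated with BBr3 to 2-ethyl-4,6-dihydroxybenzaldehyde F8 and benzylated (BnBr, K2CO3, DMF) to 2,4-bis(benzyloxy)-6-ethylbenzaldehyde F9.
- The operations already described are then repeated. Addition of 5 gives 1-[2,4-bis(benzyloxy)-6-ethylphenyl]-5,5-diethoxypent-2-yn-1-ol F10, and MnO2 gives 1-[2,4-bis(benzyloxy)-6-ethylphenyl]-5,5-diethoxypent-2-yn-1-one F11.
- Heating F11 with 8 gives, through [3-(2,2-diethoxyethyl)-1-methoxybicyclo[2.2.2]octa-2,5-dien-2-yl][2,4-bis(benzyloxy)-6-ethylphenyl]methanone F12, the ketone [2,4-bis(benzyloxy)-6-ethylphenyl][2-(2,2-diethoxyethyl)-6-methoxyphenyl]methanone F13.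
- Hydrolysis gives 2-{2-[2,4-bis(benzyloxy)-6-ethylbenzoyl]-3-methoxyphenyl}acetaldehyde F14. Addition of 13 gives 6-(3-{2-[2,4-bis(benzyloxy)-6-ethylbenzoyl]-3-methoxyphenyl}-2-hydroxypropyl)-2,2-dimethyl-4H-1,3-dioxin-4-one F15.
- Dess–Martin oxidation gives 6-(3-{2-[2,4-bis(benzyloxy)-6-ethylbenzoyl]-3-methoxyphenyl}-2-oxopropyl)-2,2-dimethyl-4H-1,3-dioxin-4-one F16.
- Thermolysis gives, through 6-{2-[2,4-bis(benzyloxy)-6-ethylbenzoyl]-3-methoxyphenyl}hex-1-ene-1,3,5-trione F17, the pyranone 6-({2-[2,4-bis(benzyloxy)-6-ethylbenzoyl]-3-methoxyphenyl}methyl)-4-hydroxy-2H-pyran-2-one F18.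
- BCl3 with pentamethylbenzene as benzyl cation trap (CH2Cl2, −78 to 0 °C) then removes both benzyl groups and the ring B methyl ether ortho to the ketone, giving 18 under milder Lewis acidity.

Further compounds
F1 | step 4 | 5,5-diethoxypent-2-ynal | O=CC#CCC(OCC)OCC
F2 | step 4 | 3-(2,2-diethoxyethyl)-1-methoxybicyclo[2.2.2]octa-2,5-diene-2-carbaldehyde, racemic | COC12CCC(C=C1)C(CC(OCC)OCC)=C2C=O
F3 | step 4 | 2-(2,2-diethoxyethyl)-6-methoxybenzaldehyde | COc1cccc(CC(OCC)OCC)c1C=O
F4 | step 4 | 2-bromo-1-ethyl-3,5-dimethoxybenzene | CCc1cc(OC)cc(OC)c1Br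
F5 | step 4 | (2-ethyl-4,6-dimethoxyphenyl)lithium | CCc1cc(OC)cc(OC)c1[Li]
F6 | step 4 | [2-(2,2-diethoxyethyl)-6-methoxyphenyl](2-ethyl-4,6-dimethoxyphenyl)methanol, racemic | CCc1cc(OC)cc(OC)c1C(O)c1c(OC)cccc1CC(OCC)OCC
F7 | step 6 | 2,2-dimethyl-4-methylidene-6-(trimethylsilyloxy)-4H-1,3-dioxine | C=C1C=C(O[Si](C)(C)C)OC(C)(C)O1
F8 | step 9 | 2-ethyl-4,6-dihydroxybenzaldehyde | CCc1cc(O)cc(O)c1C=O
F9 | step 9 | 2,4-bis(benzyloxy)-6-ethylbenzaldehyde | CCc1cc(OCc2ccccc2)cc(OCc2ccccc2)c1C=O
F10 | step 9 | 1-[2,4-bis(benzyloxy)-6-ethylphenyl]-5,5-diethoxypent-2-yn-1-ol, racemic | CCc1cc(OCc2ccccc2)cc(OCc2ccccc2)c1C(O)C#CCC(OCC)OCC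
F11 | step 9 | 1-[2,4-bis(benzyloxy)-6-ethylphenyl]-5,5-diethoxypent-2-yn-1-one | CCc1cc(OCc2ccccc2)cc(OCc2ccccc2)c1C(=O)C#CCC(OCC)OCC
F12 | step 9 | [3-(2,2-diethoxyethyl)-1-methoxybicyclo[2.2.2]octa-2,5-dien-2-yl][2,4-bis(benzyloxy)-6-ethylphenyl]methanone, racemic | COC12CCC(C=C1)C(CC(OCC)OCC)=C2C(=O)c1c(CC)cc(OCc2ccccc2)cc1OCc1ccccc1
F13 | step 9 | [2,4-bis(benzyloxy)-6-ethylphenyl][2-(2,2-diethoxyethyl)-6-methoxyphenyl]methanone | CCc1cc(OCc2ccccc2)cc(OCc2ccccc2)c1C(=O)c1c(OC)cccc1CC(OCC)OCC
F14 | step 9 | 2-{2-[2,4-bis(benzyloxy)-6-ethylbenzoyl]-3-methoxyphenyl}acetaldehyde | CCc1cc(OCc2ccccc2)cc(OCc2ccccc2)c1C(=O)c1c(OC)cccc1CC=O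
F15 | step 9 | 6-(3-{2-[2,4-bis(benzyloxy)-6-ethylbenzoyl]-3-methoxyphenyl}-2-hydroxypropyl)-2,2-dimethyl-4H-1,3-dioxin-4-one, racemic | CCc1cc(OCc2ccccc2)cc(OCc2ccccc2)c1C(=O)c1c(OC)cccc1CC(O)CC1=CC(=O)OC(C)(C)O1
F16 | step 9 | 6-(3-{2-[2,4-bis(benzyloxy)-6-ethylbenzoyl]-3-methoxyphenyl}-2-oxopropyl)-2,2-dimethyl-4H-1,3-dioxin-4-one | CCc1cc(OCc2ccccc2)cc(OCc2ccccc2)c1C(=O)c1c(OC)cccc1CC(=O)CC1=CC(=O)OC(C)(C)O1
F17 | step 9 | 6-{2-[2,4-bis(benzyloxy)-6-ethylbenzoyl]-3-methoxyphenyl}hex-1-ene-1,3,5-trione | CCc1cc(OCc2ccccc2)cc(OCc2ccccc2)c1C(=O)c1c(OC)cccc1CC(=O)CC(=O)C=C=O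
F18 | step 9 | 6-({2-[2,4-bis(benzyloxy)-6-ethylbenzoyl]-3-methoxyphenyl}methyl)-4-hydroxy-2H-pyran-2-one | CCc1cc(OCc2ccccc2)cc(OCc2ccccc2)c1C(=O)c1c(OC)cccc1Cc1cc(O)cc(=O)o1
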